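## The problem

Target 29 is a diaryl ether of two phloroglucinol units whose oxygens sit in three states: two aryl hydrogen sulfates, three free phenols and the bridging ether oxygen. It has no stereocentre, so nothing has to be controlled in space and everything has to be controlled in position. Ring A (C1' ether carbon, C3' hydroxyl, C5' sulfate) is a phloroglucinol whose three oxygens must all become different, which forces a desymmetrisation of a cheap symmetric phenol. Ring B (C1 ether carbon, C2 and C6 hydroxyl, C4 sulfate, C3 and C5 CH) carries the bridging oxygen on a carbon flanked by two oxygenated carbons, so a late Ullmann or SNAr union at C1 would have to be forced onto a doubly ortho-substituted, electron-rich position. Aryl sulfate monoesters are lost in acid and make intermediates hard to purify, so they must be installed next to last and followed only by a neutral deprotection. The polyhydroxylated core is also air-sensitive as a phenolate. The feature that opens a non-classical solution is the pattern of ring B itself: oxygen on C1, C2, C4 and C6 and hydrogen on C3 and C5 is what a cyclobutenone–ynol ether benzannulation delivers. C1 can enter as the sp3 carbon C4 of a cyclobutenone that already bears the ring A aryloxy group, and C3–C4 can come from an oxygenated alkyne. In that assembly the C2, C4 and C6 oxygens are born as phenol, silyl ether and benzyl ether, so the sulfation site of ring B is marked by the bond construction.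

## Retrosynthesis

**Sulfates and benzyl ethers (29 ⇒ 28 ⇒ 27).** The three O–benzyl bonds are cut last in the forward sense and the two S–O bonds just before them, which leads from 29 through the tribenzyl bis(sulfate) 28 to diol 27. Sulfating a fully deprotected pentaol would mean choosing two of five phenols, whereas 27 shows exactly the two hydroxyls that must be sulfated and hides the other three as ethers. The forward steps must give complete twofold O-sulfation and then a hydrogenolysis that leaves the S–O bonds and the diaryl ether intact.

**Protecting-group relay (27 ⇒ 26 ⇒ 25 ⇒ 24).** No skeletal bond is cut here. The C4 hydroxyl of 27 is traced to the silyl ether of 26, the C5' hydroxyl to the methoxymethyl ether of 25, and the C2 benzyl ether of 25 to the single free phenol of 24. Phenol 24 is the simplification: its four non-bridging oxygens already carry four different labels (free OH, silyl, benzyl, methoxymethyl), so each later step addresses one site without competition.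

**Ring B (24 ⇒ 14 + 19).** Ring B is opened at C2–C3 and C4–C5, the bonds to the two alkyne carbons, and at C1–C2, the bond that the electrocyclisation re-forms. This leads to the racemic 4-aryloxycyclobutenone 14 and the siloxyalkyne 19, through vinylketene 20, vinylcyclobutenone 21, dienylketene 22 and dienone 23. Against a cut of the diaryl ether bond at C1, this cut avoids coupling at a hindered 2,6-dioxygenated position and delivers the C2, C4 and C6 oxygens already differentiated. Against oxygenating a preformed ring, it leaves no regiochemical choice among C–H bonds. The forward reaction must open 14 thermally, add 19 with the silyloxy carbon on the ketene α-carbon, and aromatise without losing the silyl or acetal groups.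

**Siloxyalkyne (19 ⇒ 15 + 16).** The O–Si bond and the C–O bond of 19 are cut, leading through lithium ethynolate 18 and lithium acetylide 17 to acetylene 15 and the silyl triflate 16. The ynolate is the only practical oxygen nucleophile on an sp carbon. A bulky silyl group is needed to steer silylation to oxygen and to keep the ynol ether from rearranging to a silylketene.

**Cyclobutenone (14 ⇒ 6 + 11).** The four-membered ring is cut at C1–C2 and C3–C4, the two bonds of a ketene–ynol ether [2+2] cycloaddition. This gives aryloxyketene 13, made from acid 6 through acid chloride 12, and benzyloxyethyne 11. The bridging C–O bond then already exists in 6 as a simple aryloxyacetate, so it is made by alkylation of a phenoxide with an unhindered primary halide and not by arylation. The forward step needs the usual ynol ether regiochemistry and neutral conditions for the acetal.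

**Ynol ether (11 ⇒ 7 + 8).** The C(sp)–O bond of 11 is traced to benzyl alcohol 7 and trichloroethylene 8 through the dichlorovinyl ether 9 and the lithium acetylide 10. Benzyl is chosen because it ends up on the C6 oxygen and leaves in the final hydrogenolysis together with the other benzyl groups.

**Ring A acid (6 ⇒ 5 ⇒ 3 + 4; 3 ⇒ 2 ⇒ 1).** The O–CH2 bond of ester 5 is cut to phenol 3 and ethyl bromoacetate 4. Phenol 3 is traced through the mono-benzyl ether 2 to phloroglucinol 1. The two statistical mono-protections sit at the very start, on the cheapest material of the route, where recycling costs little.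

## Roads not taken

Alternative 1: The cut is at the two C–O bonds of the future sulfates, C5'–O on ring A and C4–O on ring B. The precursor is the tripivalate diaryl ether A1, which has hydrogen at both sites. In the forward key step a bipyridine-ligated iridium borylation catalyst and a diboron reagent borylate the only C–H positions on each ring that have no ortho substituent, and a peroxymonosulfate oxidant added to the same flask turns both C–B bonds into hydroxyls to give diol A2. Its merits are real. The two new hydroxyls are exactly the sulfation sites, the other three oxygens are already masked, the steric rule for this borylation is dependable on 1,3-di- and 1,2,3-trisubstituted arenes, and the whole route should be clearly shorter than the chosen one. Its weak points lie on either side of the key step. A1 still has to be made by arylating a 2,6-dioxygenated phenol at its hindered oxygen, which is the coupling the chosen plan avoids. The twofold borylation has to go to completion on both rings, or mixtures of mono- and bis-functionalised material are carried into the sulfation. The three pivalates can only be removed by basic solvolysis or hydride in the presence of the sulfates, which exposes the oxidation-prone pentaoxygenated diaryl ether as a phenolate. In step economy this road is better than the chosen plan. The chosen plan sets against it that every oxygen position is fixed by bond construction instead of by steric selection, that the bridging ether is made by a simple alkylation, and that the final deprotection is neutral.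

Alternative 2: The cut is inside ring A, at the C–C bond between a former methyl carbon and a former lactone carbonyl carbon. The precursor is the 4-aryloxy-6-methylpyran-2-one A3, made by attaching the ring B phenol A5 to C4 of an activated 6-methylpyran-2-one. In the forward key step Mg(OMe)2 in methanol opens the lactone and the liberated methyl ketone enolate closes onto the ester in a Claisen condensation, which aromatises to the 5-aryloxyresorcinol A4. The merits are a cheap polyketide-type starting material, no thermally sensitive ynol ethers and a ring A made with its oxygens in place. The weak points are threefold. A3 is a vinylogous carbonate, so methoxide can add at C4 and expel the hindered phenoxide instead of opening the lactone, and the cyclisation needs the less acidic terminal methyl to react. A4 carries two equivalent hydroxyls on ring A, so the mono-sulfate/mono-phenol pattern needs a statistical step late in the route on valuable material. The harder ring, ring B with three differentiated oxygens, is left to a separate classical synthesis of A5. The chosen plan also contains statistical steps, but they are its first two and are run on phloroglucinol. It builds the ring whose differentiation is difficult and lets the annulation do that differentiation.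

Alternative 3: The cut is at C2–C3 and C5–C6 of ring B. The precursors are dimethyl 3-oxopentanedioate A6 and the aryloxymalonate A7. In the forward key step NaOMe in hot methanol would acylate both α-carbons of A6 with the two ester groups of A7 and close ring B as the trihydroxyisophthalate A8. The merits are very cheap reagents and a ring B that appears with all four oxygens and the ether linkage in one operation. The weak points are serious for this target. A7 is deprotonated at its own α-carbon under the conditions and then stops being an electrophile, while A6 self-condenses readily. The two esters of A8 must be removed afterwards by hydrolysis and decarboxylation. The three hydroxyls of A8 emerge unprotected, so telling the C4 hydroxyl from the C2 and C6 hydroxyls would rest on a modest steric difference. The chosen plan has a longer sequence to its annulation partners but delivers the C2, C4 and C6 oxygens with three different labels and no excess carbon.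

Key step: step 8

Assumption: aryl hydrogen sulfates are handled as salts, so 28 and 29 would be isolated as disodium salts; they are written below as the neutral acids, which is how the target is drawn.

## Route

Step 1
Reactants: 1 phloroglucinol (benzene-1,3,5-triol)
Product: 2 5-(benzyloxy)benzene-1,3-diol
Conditions: BnBr (0.33 equiv), K2CO3, DMF, 0 °C → rt
Reagents that add atoms: benzyl bromide, BrCc1ccccc1
Why: Williamson O-benzylation of a phenoxide; a threefold excess of the triol makes the mono-ether the main product by statistics, and unreacted water-soluble 1 is washed out and recovered. A polar aprotic solvent with carbonate favours O- over C-alkylation of the ambident phloroglucinol anion.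

Step 2
Reactants: 2 5-(benzyloxy)benzene-1,3-diol
Product: 3 3-(benzyloxy)-5-(methoxymethoxy)phenol
Conditions: MOMCl (1.0 equiv), iPr2NEt, CH2Cl2, 0 °C → rt
Reagents that add atoms: chloromethyl methyl ether, COCCl
Why: Statistical mono-protection of a symmetric resorcinol by alkylation with an α-chloro ether; diol, mono-ether and bis-ether differ strongly in polarity, and recovered 2 is recycled.

Step 3
Reactants: 3 3-(benzyloxy)-5-(methoxymethoxy)phenol; 4 ethyl bromoacetate
Product: 5 ethyl 2-[3-(benzyloxy)-5-(methoxymethoxy)phenoxy]acetate
Conditions: K2CO3, acetone, reflux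
Reagents that add atoms: none
Why: Williamson ether synthesis of a phenoxide with an α-bromo ester, a fast SN2 reaction at an unhindered primary carbon; this makes the future bridging C–O bond, and both protecting groups are inert to carbonate.

Step 4
Reactants: 5 ethyl 2-[3-(benzyloxy)-5-(methoxymethoxy)phenoxy]acetate
Product: 6 2-[3-(benzyloxy)-5-(methoxymethoxy)phenoxy]acetic acid
Conditions: LiOH, THF/H2O, 0 °C → rt; then 1 M HCl, 0 °C, to pH 3–4
Reagents that add atoms: lithium hydroxide, [Li+].[OH-]
Why: Ester saponification; benzyl and methoxymethyl ethers are stable to hydroxide, and brief cold acidification does not cleave the acetal.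

Step 5
Reactants: 7 benzyl alcohol; 8 trichloroethylene
Product: 11 (benzyloxy)ethyne, via benzyl (E)-1,2-dichlorovinyl ether 9 (not isolated), via lithium (benzyloxy)ethynide 10 (not isolated)
Conditions: KH, THF, 0 °C; 8, 0 °C → rt; n-BuLi (2.4 equiv), −78 °C; MeOH, −78 → 0 °C
Reagents that add atoms: none
Why: Greene's one-pot ynol ether synthesis: the potassium alkoxide adds to dichloroacetylene formed in situ to give 9, which n-BuLi converts by dehydrochlorination and chlorine–lithium exchange into 10, and protonation gives 11. Benzyl has no β-hydrogen for retro-ene loss of ketene; 11 is kept cold and in solution because benzyl alkynyl ethers rearrange on warming.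

Step 6
Reactants: 6 2-[3-(benzyloxy)-5-(methoxymethoxy)phenoxy]acetic acid; 11 (benzyloxy)ethyne
Product: 14 racemic 3-(benzyloxy)-4-[3-(benzyloxy)-5-(methoxymethoxy)phenoxy]cyclobut-2-en-1-one, via aryloxyacetyl chloride 12 (not isolated), via aryloxyketene 13 (not isolated)
Conditions: 1-chloro-N,N,2-trimethylprop-1-en-1-amine, CH2Cl2, 0 °C; then 11 (2.5 equiv), Et3N (slow addition), 0 °C → rt
Reagents that add atoms: none
Why: Ketene–ynol ether [2+2] cycloaddition: 12 is formed without HCl, so the acetal and the electron-rich ring are spared, and Et3N dehydrochlorinates it to 13. The nucleophilic terminal carbon of 11 attacks the ketene carbonyl carbon and the benzyloxy carbon bonds to the aryloxy-bearing carbon, giving the 3-alkoxycyclobutenone; the C4 stereocentre forms racemic and disappears in step 8.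

Step 7
Reactants: 15 acetylene; 16 triisopropylsilyl trifluoromethanesulfonate
Product: 19 (triisopropylsilyloxy)ethyne, via lithium acetylide 17 (not isolated), via lithium ethynolate 18 (not isolated)
Conditions: 15, n-BuLi, THF, −78 °C; t-BuOOLi (from t-BuOOH and LiN(SiMe3)2), −78 → −10 °C; 16, −78 → 0 °C
Reagents that add atoms: tert-butyl hydroperoxide, CC(C)(C)OO
Why: Ynolate formation by electrophilic oxygenation of a lithium acetylide with lithium tert-butyl peroxide, followed by O-silylation; the bulky triisopropylsilyl group directs silylation to oxygen and makes the ynol ether stable enough to handle.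

Step 8
Reactants: 14 racemic 3-(benzyloxy)-4-[3-(benzyloxy)-5-(methoxymethoxy)phenoxy]cyclobut-2-en-1-one; 19 (triisopropylsilyloxy)ethyne
Product: 24 3-(benzyloxy)-2-[3-(benzyloxy)-5-(methoxymethoxy)phenoxy]-5-(triisopropylsilyloxy)phenol, via vinylketene 20 (not isolated), via 4-vinylcyclobutenone 21 (not isolated), via dienylketene 22 (not isolated), via cyclohexadienone 23 (not isolated)
Conditions: 19 (2.5 equiv), toluene (0.1 M), 80 → 110 °C, sealed tube, Ar
Reagents that add atoms: none
Why: Danheiser benzannulation of a cyclobutenone with a siloxyalkyne, the closest known reaction type being this same annulation with 1-siloxy-1-alkynes (here the cyclobutenone carries a 4-aryloxy group and the alkyne is the terminal parent). Heating opens 14 by conrotatory 4π electrocyclic cleavage of the C1–C4 bond with the aryloxy donor turning outward, which gives vinylketene 20 with hydrogen on the inside of the diene terminus. The ketene C=C of 20 adds 19 in a [2+2] step in which the nucleophilic terminal alkyne carbon attacks the ketene carbonyl carbon (new C2–C3 bond of ring B) and the silyloxy carbon bonds to the ketene α-carbon (new C4–C5 bond), giving 21. A second 4π opening of 21 gives dienylketene 22, and ring B closes by thermal disrotatory 6π electrocyclisation between the ketene carbon and the aryloxy-bearing terminus (C2–C1), a six-membered carbocyclic closure; dienone 23 then tautomerises irreversibly to phenol 24. No stereocentre is set: the stereocentre of 14 becomes sp2 in 20 and the sp3 carbon of 23 is lost on aromatisation. The selectivity needed is the orientation of the [2+2] addition, secured by the polarisation of the ynol ether, which places the silyloxy carbon para to the aryloxy carbon. Outward rotation of the aryloxy group keeps the cyclising terminus unhindered, and excess 19 at moderate dilution keeps the phenolic product from being acylated by 20.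

Step 9
Reactants: 24 3-(benzyloxy)-2-[3-(benzyloxy)-5-(methoxymethoxy)phenoxy]-5-(triisopropylsilyloxy)phenol; 7 benzyl alcohol
Product: 25 {3,5-bis(benzyloxy)-4-[3-(benzyloxy)-5-(methoxymethoxy)phenoxy]phenoxy}tri(propan-2-yl)silane
Conditions: PPh3, DIAD, THF, 0 °C → rt
Reagents that add atoms: none
Why: Mitsunobu etherification of a phenol with a primary alcohol; the neutral conditions avoid a phenoxide that could shuffle the aryl silyl ether, and 24 has only one free hydroxyl.

Step 10
Reactants: 25 {3,5-bis(benzyloxy)-4-[3-(benzyloxy)-5-(methoxymethoxy)phenoxy]phenoxy}tri(propan-2-yl)silane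
Product: 26 3-(benzyloxy)-5-[2,6-bis(benzyloxy)-4-(triisopropylsilyloxy)phenoxy]phenol
Conditions: HCl (cat.), MeOH/THF, 45 °C
Reagents that add atoms: none
Why: Acid-catalysed acetal exchange of an aryl methoxymethyl ether in methanol, which carries the formaldehyde unit away as dimethoxymethane instead of letting it attack the electron-rich rings. Benzyl ethers are inert and the aryl silyl ether is largely stable; any loss of it is harmless because step 11 removes it.

Step 11
Reactants: 26 3-(benzyloxy)-5-[2,6-bis(benzyloxy)-4-(triisopropylsilyloxy)phenoxy]phenol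
Product: 27 3,5-bis(benzyloxy)-4-[3-(benzyloxy)-5-hydroxyphenoxy]phenol
Conditions: Bu4NF, AcOH, THF, 0 °C
Reagents that add atoms: none
Why: Fluoride cleavage of an aryl silyl ether, driven by the Si–F bond; acetic acid buffers the phenoxide so that the electron-rich diol is not oxidised.

Step 12
Reactants: 27 3,5-bis(benzyloxy)-4-[3-(benzyloxy)-5-hydroxyphenoxy]phenol
Product: 28 3,5-bis(benzyloxy)-4-[3-(benzyloxy)-5-(sulfooxy)phenoxy]phenyl hydrogen sulfate
Conditions: SO3·pyridine (6 equiv), pyridine, 40 °C; NaHCO3 work-up (disodium salt)
Reagents that add atoms: sulfur trioxide–pyridine complex, O=S(=O)([O-])[n+]1ccccc1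
Why: O-Sulfation of phenols with an amine–SO3 complex; the only two free hydroxyls of 27 are the two sulfation sites and both are unhindered, and the sulfates are kept as salts from here on.

Step 13
Reactants: 28 3,5-bis(benzyloxy)-4-[3-(benzyloxy)-5-(sulfooxy)phenoxy]phenyl hydrogen sulfate
Product: 29 3,5-dihydroxy-4-[3-hydroxy-5-(sulfooxy)phenoxy]phenyl hydrogen sulfate
Conditions: H2 (1 atm), 10% Pd/C, MeOH/H2O, rt (on the disodium salt)
Reagents that add atoms: none
Why: Catalytic hydrogenolysis of three benzyl aryl ethers under neutral conditions; aryl sulfate salts and the diaryl ether bond are not reduced by H2 over Pd/C.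

## Compound list

1 | phloroglucinol (benzene-1,3,5-triol) | Oc1cc(O)cc(O)c1 | starting material
2 | 5-(benzyloxy)benzene-1,3-diol | Oc1cc(O)cc(OCc2ccccc2)c1 | intermediate
3 | 3-(benzyloxy)-5-(methoxymethoxy)phenol | Oc1cc(OCc2ccccc2)cc(OCOC)c1 | intermediate
4 | ethyl bromoacetate | CCOC(=O)CBr | starting material
5 | ethyl 2-[3-(benzyloxy)-5-(methoxymethoxy)phenoxy]acetate | CCOC(=O)COc1cc(OCc2ccccc2)cc(OCOC)c1 | intermediate
6 | 2-[3-(benzyloxy)-5-(methoxymethoxy)phenoxy]acetic acid | OC(=O)COc1cc(OCc2ccccc2)cc(OCOC)c1 | intermediate
7 | benzyl alcohol | OCc1ccccc1 | starting material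
8 | trichloroethylene | ClC=C(Cl)Cl | starting material
9 | benzyl (E)-1,2-dichlorovinyl ether | Cl/C=C(/Cl)OCc1ccccc1 | intermediate
10 | lithium (benzyloxy)ethynide | [Li]C#COCc1ccccc1 | intermediate
11 | (benzyloxy)ethyne | C#COCc1ccccc1 | intermediate
12 | 2-[3-(benzyloxy)-5-(methoxymethoxy)phenoxy]acetyl chloride | ClC(=O)COc1cc(OCc2ccccc2)cc(OCOC)c1 | intermediate
13 | 2-[3-(benzyloxy)-5-(methoxymethoxy)phenoxy]ethen-1-one (aryloxyketene) | O=C=COc1cc(OCc2ccccc2)cc(OCOC)c1 | intermediate
14 | racemic 3-(benzyloxy)-4-[3-(benzyloxy)-5-(methoxymethoxy)phenoxy]cyclobut-2-en-1-one | O=C1C=C(OCc2ccccc2)C1Oc1cc(OCc2ccccc2)cc(OCOC)c1 | intermediate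
15 | acetylene | C#C | starting material
16 | triisopropylsilyl trifluoromethanesulfonate | CC(C)[Si](OS(=O)(=O)C(F)(F)F)(C(C)C)C(C)C | starting material
17 | lithium acetylide | [Li]C#C | intermediate
18 | lithium ethynolate | [Li]OC#C | intermediate
19 | (triisopropylsilyloxy)ethyne | C#CO[Si](C(C)C)(C(C)C)C(C)C | intermediate
20 | (3Z)-3-(benzyloxy)-4-[3-(benzyloxy)-5-(methoxymethoxy)phenoxy]buta-1,3-dien-1-one (vinylketene) | O=C=C/C(OCc1ccccc1)=C/Oc1cc(OCc2ccccc2)cc(OCOC)c1 | intermediate
21 | racemic 4-{(Z)-1-(benzyloxy)-2-[3-(benzyloxy)-5-(methoxymethoxy)phenoxy]ethenyl}-3-(triisopropylsilyloxy)cyclobut-2-en-1-one | O=C1C=C(O[Si](C(C)C)(C(C)C)C(C)C)C1/C(OCc1ccccc1)=C/Oc1cc(OCc2ccccc2)cc(OCOC)c1 | intermediate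
22 | (3E,5Z)-5-(benzyloxy)-6-[3-(benzyloxy)-5-(methoxymethoxy)phenoxy]-3-(triisopropylsilyloxy)hexa-1,3,5-trien-1-one (dienylketene) | O=C=C/C(O[Si](C(C)C)(C(C)C)C(C)C)=C\C(OCc1ccccc1)=C\Oc1cc(OCc2ccccc2)cc(OCOC)c1 | intermediate
23 | racemic 5-(benzyloxy)-6-[3-(benzyloxy)-5-(methoxymethoxy)phenoxy]-3-(triisopropylsilyloxy)cyclohexa-2,4-dien-1-one | O=C1C=C(O[Si](C(C)C)(C(C)C)C(C)C)C=C(OCc2ccccc2)C1Oc1cc(OCc2ccccc2)cc(OCOC)c1 | intermediate
24 | 3-(benzyloxy)-2-[3-(benzyloxy)-5-(methoxymethoxy)phenoxy]-5-(triisopropylsilyloxy)phenol | Oc1cc(O[Si](C(C)C)(C(C)C)C(C)C)cc(OCc2ccccc2)c1Oc1cc(OCc2ccccc2)cc(OCOC)c1 | intermediate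
25 | {3,5-bis(benzyloxy)-4-[3-(benzyloxy)-5-(methoxymethoxy)phenoxy]phenoxy}tri(propan-2-yl)silane | CC(C)[Si](Oc1cc(OCc2ccccc2)c(Oc2cc(OCc3ccccc3)cc(OCOC)c2)c(OCc2ccccc2)c1)(C(C)C)C(C)C | intermediate
26 | 3-(benzyloxy)-5-[2,6-bis(benzyloxy)-4-(triisopropylsilyloxy)phenoxy]phenol | Oc1cc(OCc2ccccc2)cc(Oc2c(OCc3ccccc3)cc(O[Si](C(C)C)(C(C)C)C(C)C)cc2OCc2ccccc2)c1 | intermediate
27 | 3,5-bis(benzyloxy)-4-[3-(benzyloxy)-5-hydroxyphenoxy]phenol | Oc1cc(OCc2ccccc2)c(Oc2cc(OCc3ccccc3)cc(O)c2)c(OCc2ccccc2)c1 | intermediate
28 | 3,5-bis(benzyloxy)-4-[3-(benzyloxy)-5-(sulfooxy)phenoxy]phenyl hydrogen sulfate (handled as the disodium salt) | O=S(=O)(O)Oc1cc(OCc2ccccc2)c(Oc2cc(OCc3ccccc3)cc(OS(=O)(=O)O)c2)c(OCc2ccccc2)c1 | intermediate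
29 | 3,5-dihydroxy-4-[3-hydroxy-5-(sulfooxy)phenoxy]phenyl hydrogen sulfate (handled as the disodium salt) | O=S(=O)(O)Oc1cc(O)cc(Oc2c(O)cc(OS(=O)(=O)O)cc2O)c1 | target

## Step count and risk

Total: 13 steps. Longest linear sequence: 11 steps (1, 2, 3, 4, 6, 8, 9, 10, 11, 12, 13); steps 5 and 7 are side branches.

**Step 8 (key step).** The most likely failure is that the terminal siloxyalkyne is consumed faster than it is trapped, by thermal 1,3-silyl shift to a silylketene or by oligomerisation at the temperature needed to open 14. Acylation of the phenolic product by unconsumed vinylketene is the second concern. If the annulation cannot be made to work, the diaryl ether is built classically. The fallback sets out from phenol 3 and returns at 27.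
- Commercial 4-bromo-3,5-dihydroxybenzoic acid is perbenzylated (BnBr, K2CO3, DMF) to benzyl 3,5-bis(benzyloxy)-4-bromobenzoate F1.
- Ligand-assisted Ullmann etherification of F1 with 3 (CuI, N,N-dimethylglycine, Cs2CO3, dioxane, 100 °C), helped by the para ester, gives benzyl 3,5-bis(benzyloxy)-4-[3-(benzyloxy)-5-(methoxymethoxy)phenoxy]benzoate F2.
- LiAlH4 reduces F2 to {3,5-bis(benzyloxy)-4-[3-(benzyloxy)-5-(methoxymethoxy)phenoxy]phenyl}methanol F3.
- MnO2 oxidises F3 to 3,5-bis(benzyloxy)-4-[3-(benzyloxy)-5-(methoxymethoxy)phenoxy]benzaldehyde F4.
- Baeyer–Villiger oxidation with mCPBA gives 3,5-bis(benzyloxy)-4-[3-(benzyloxy)-5-(methoxymethoxy)phenoxy]phenyl formate F5.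
- Methanolysis (K2CO3, MeOH) gives 3,5-bis(benzyloxy)-4-[3-(benzyloxy)-5-(methoxymethoxy)phenoxy]phenol F6, and HCl in methanol removes the acetal to give 27.

**Step 7.** Monolithium acetylide can disproportionate to insoluble Li2C2 before oxygen transfer is complete, and the small, volatile product can be lost or silylated on carbon. The fallback blocks the alkyne carbon. It sets out from 16 and returns at 24.
- (Trimethylsilyl)acetylene is lithiated, oxidised with lithium tert-butyl peroxide and O-silylated with 16 to triisopropyl{[(trimethylsilyl)ethynyl]oxy}silane F7.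
- Heating F7 with 14 under the conditions of step 8 gives 3-(benzyloxy)-2-[3-(benzyloxy)-5-(methoxymethoxy)phenoxy]-5-(triisopropylsilyloxy)-6-(trimethylsilyl)phenol F8.
- Brief ipso-protodesilylation of the doubly ortho-oxygenated aryl silane (CF3CO2H, CH2Cl2, 0 °C) returns 24.

**Step 6.** The acid chloride can close onto the electron-rich ring A in an intramolecular Friedel–Crafts acylation, and the aryloxyketene can dimerise faster than it is trapped by the ynol ether. The fallback moves the C–O bond formation to after the four-membered ring is made. It sets out from 11 and 3 and returns at 14.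
- Chloroketene, generated from chloroacetyl chloride and Et3N, adds 11 to give 3-(benzyloxy)-4-chlorocyclobut-2-en-1-one F9.
- The phenoxide of 3 (K2CO3, acetone, 0 °C) displaces the activated α-chloride of F9 to give 14.

**Step 12.** The second sulfation may stall, and the polar bis-sulfate salt may partly hydrolyse during purification. The fallback carries the sulfates as neutral diesters. It sets out from 27 and returns at 28.
- Diol 27 is treated with 2,2,2-trichloroethyl chlorosulfate (Et3N, DMAP, THF) to give the chromatographable bis(2,2,2-trichloroethyl sulfate) F10.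
- Zn and HCO2NH4 in methanol remove both trichloroethyl groups by reductive fragmentation to give 28.

## Further compounds

F1 | step 8 | benzyl 3,5-bis(benzyloxy)-4-bromobenzoate | O=C(OCc1ccccc1)c1cc(OCc2ccccc2)c(Br)c(OCc2ccccc2)c1
F2 | step 8 | benzyl 3,5-bis(benzyloxy)-4-[3-(benzyloxy)-5-(methoxymethoxy)phenoxy]benzoate | O=C(OCc1ccccc1)c1cc(OCc2ccccc2)c(Oc2cc(OCc3ccccc3)cc(OCOC)c2)c(OCc2ccccc2)c1
F3 | step 8 | {3,5-bis(benzyloxy)-4-[3-(benzyloxy)-5-(methoxymethoxy)phenoxy]phenyl}methanol | OCc1cc(OCc2ccccc2)c(Oc2cc(OCc3ccccc3)cc(OCOC)c2)c(OCc2ccccc2)c1
F4 | step 8 | 3,5-bis(benzyloxy)-4-[3-(benzyloxy)-5-(methoxymethoxy)phenoxy]benzaldehyde | O=Cc1cc(OCc2ccccc2)c(Oc2cc(OCc3ccccc3)cc(OCOC)c2)c(OCc2ccccc2)c1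
F5 | step 8 | 3,5-bis(benzyloxy)-4-[3-(benzyloxy)-5-(methoxymethoxy)phenoxy]phenyl formate | O=COc1cc(OCc2ccccc2)c(Oc2cc(OCc3ccccc3)cc(OCOC)c2)c(OCc2ccccc2)c1
F6 | step 8 | 3,5-bis(benzyloxy)-4-[3-(benzyloxy)-5-(methoxymethoxy)phenoxy]phenol | Oc1cc(OCc2ccccc2)c(Oc2cc(OCc3ccccc3)cc(OCOC)c2)c(OCc2ccccc2)c1
F7 | step 7 | triisopropyl{[(trimethylsilyl)ethynyl]oxy}silane | C[Si](C)(C)C#CO[Si](C(C)C)(C(C)C)C(C)C
F8 | step 7 | 3-(benzyloxy)-2-[3-(benzyloxy)-5-(methoxymethoxy)phenoxy]-5-(triisopropylsilyloxy)-6-(trimethylsilyl)phenol | Oc1c([Si](C)(C)C)c(O[Si](C(C)C)(C(C)C)C(C)C)cc(OCc2ccccc2)c1Oc1cc(OCc2ccccc2)cc(OCOC)c1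
F9 | step 6 | racemic 3-(benzyloxy)-4-chlorocyclobut-2-en-1-one | O=C1C=C(OCc2ccccc2)C1Cl
F10 | step 12 | 3,5-bis(benzyloxy)-4-[3-(benzyloxy)-5-{[(2,2,2-trichloroethoxy)sulfonyl]oxy}phenoxy]phenyl 2,2,2-trichloroethyl sulfate | ClC(Cl)(Cl)COS(=O)(=O)Oc1cc(OCc2ccccc2)c(Oc2cc(OCc3ccccc3)cc(OS(=O)(=O)OCC(Cl)(Cl)Cl)c2)c(OCc2ccccc2)c1
A1 | alternative 1 | 2-[3-(pivaloyloxy)phenoxy]-1,3-phenylene bis(2,2-dimethylpropanoate) | CC(C)(C)C(=O)Oc1cccc(Oc2c(OC(=O)C(C)(C)C)cccc2OC(=O)C(C)(C)C)c1
A2 | alternative 1 | 5-hydroxy-2-[3-hydroxy-5-(pivaloyloxy)phenoxy]-1,3-phenylene bis(2,2-dimethylpropanoate) | CC(C)(C)C(=O)Oc1cc(O)cc(Oc2c(OC(=O)C(C)(C)C)cc(O)cc2OC(=O)C(C)(C)C)c1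
A3 | alternative 2 | 4-[2,6-bis(benzyloxy)-4-(methoxymethoxy)phenoxy]-6-methyl-2H-pyran-2-one | Cc1cc(Oc2c(OCc3ccccc3)cc(OCOC)cc2OCc2ccccc2)cc(=O)o1
A4 | alternative 2 | 5-[2,6-bis(benzyloxy)-4-(methoxymethoxy)phenoxy]benzene-1,3-diol | Oc1cc(O)cc(Oc2c(OCc3ccccc3)cc(OCOC)cc2OCc2ccccc2)c1
A5 | alternative 2 | 2,6-bis(benzyloxy)-4-(methoxymethoxy)phenol | Oc1c(OCc2ccccc2)cc(OCOC)cc1OCc1ccccc1
A6 | alternative 3 | dimethyl 3-oxopentanedioate | COC(=O)CC(=O)CC(=O)OC
A7 | alternative 3 | dimethyl 2-[3-(benzyloxy)-5-(methoxymethoxy)phenoxy]propanedioate | COC(=O)C(Oc1cc(OCc2ccccc2)cc(OCOC)c1)C(=O)OC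
A8 | alternative 3 | dimethyl 5-[3-(benzyloxy)-5-(methoxymethoxy)phenoxy]-2,4,6-trihydroxyisophthalate | COC(=O)c1c(O)c(Oc2cc(OCc3ccccc3)cc(OCOC)c2)c(O)c(C(=O)OC)c1O
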